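**Retrosynthetic overview**
1. Target 24 ⇐ MnO2 oxidation of the ring allylic carbinol (kept as a silyl ether while the chain is built) ⇐ C25 ester from Horner–Wadsworth–Emmons (HWE) coupling of C20 aldehyde 18 with C5 phosphonate 21.
2. 18 ⇐ C15 aldehyde 14 + C5 phosphonate 15 (HWE, then ester → aldehyde).
3. C15 ester 9 ⇐ Julia–Kocienski olefination of α-cyclogeranyl tetrazolyl sulfone 7 with C5 aldehyde ester 8; the ring oxygen comes from allylic C–H oxidation of 9.
4. (S)-α-Cyclogeraniol 5 ⇐ Still–Wittig [2,3] rearrangement (C–O to C–C chirality transfer) of (R)-allylic alcohol 2 ⇐ ketoreductase reduction of achiral enone 1.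
5. No ring is formed: the single carbocycle is bought as 1.

Assumption: enone 1 is purchased, and the temporary carbinol centre made in step 8 is carried as an epimer mixture because step 19 removes it.

**Step 1**
Reactants: 1 2,4,4-trimethylcyclohex-2-en-1-one
Product: 2 (1R)-2,4,4-trimethylcyclohex-2-en-1-ol
Conditions: (R)-selective ketoreductase (NADPH-dependent alcohol dehydrogenase, picked from a panel), NADP+ (cat.), i-PrOH (10 vol %), K2HPO4/KH2PO4 buffer pH 7, MgSO4 (1 mM), 30 °C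
Reagents that add atoms: none
Why: Biocatalytic asymmetric carbonyl reduction, in which the enzyme delivers hydride from NADPH to one face of the prochiral C=O (1,2-reduction only) and so sets the R carbinol centre, with isopropanol recycling the cofactor.

**Step 2**
Reactants: 2 (1R)-2,4,4-trimethylcyclohex-2-en-1-ol
Product: 3 tributyl({[(1R)-2,4,4-trimethylcyclohex-2-en-1-yl]oxy}methyl)stannane
Conditions: KH, THF, 0 °C; then Bu3SnCH2I, 0 °C → rt
Reagents that add atoms: tributyl(iodomethyl)stannane, CCCC[Sn](CCCC)(CCCC)CI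
Why: Williamson etherification of the potassium alkoxide with a primary iodide, which does not touch the carbinol centre.

**Step 3**
Reactants: 3 tributyl({[(1R)-2,4,4-trimethylcyclohex-2-en-1-yl]oxy}methyl)stannane
Product: 5 (S)-α-cyclogeraniol [(1S)-2,6,6-trimethylcyclohex-2-en-1-yl]methanol, via lithiomethyl ether 4 (not isolated)
Conditions: n-BuLi, THF, −78 → 0 °C; then H2O
Reagents that add atoms: none
Why: Still–Wittig [2,3]-sigmatropic rearrangement, in which tin–lithium exchange gives the α-alkoxy carbanion that bonds to the alkene terminus on the face that carried oxygen (suprafacial), so the R carbinol centre is exchanged for the S carbon centre and the double bond moves to its place in the target.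

**Step 4**
Reactants: 5 [(1S)-2,6,6-trimethylcyclohex-2-en-1-yl]methanol
Product: 6 1-phenyl-5-({[(1S)-2,6,6-trimethylcyclohex-2-en-1-yl]methyl}sulfanyl)-1H-tetrazole
Conditions: 1-phenyl-1H-tetrazole-5-thiol, PPh3, DIAD, THF, 0 °C → rt
Reagents that add atoms: 1-phenyl-1H-tetrazole-5-thiol, Sc1nnnn1-c1ccccc1
Why: Mitsunobu thioetherification of the primary alcohol, with no bond to the stereocentre broken.

**Step 5**
Reactants: 6 1-phenyl-5-({[(1S)-2,6,6-trimethylcyclohex-2-en-1-yl]methyl}sulfanyl)-1H-tetrazole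
Product: 7 1-phenyl-5-({[(1S)-2,6,6-trimethylcyclohex-2-en-1-yl]methyl}sulfonyl)-1H-tetrazole
Conditions: (NH4)6Mo7O24·4H2O (10 mol %), 30% aq. H2O2, EtOH, 0 °C → rt
Reagents that add atoms: hydrogen peroxide, OO
Why: Molybdate-catalysed peroxide oxidation of sulfide to sulfone, which is much faster than epoxidation of the unactivated trisubstituted alkene.

**Step 6**
Reactants: 7 1-phenyl-5-({[(1S)-2,6,6-trimethylcyclohex-2-en-1-yl]methyl}sulfonyl)-1H-tetrazole; 8 ethyl (2E)-3-methyl-4-oxobut-2-enoate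
Product: 9 ethyl (2E,4E)-3-methyl-5-[(1S)-2,6,6-trimethylcyclohex-2-en-1-yl]penta-2,4-dienoate
Conditions: KN(SiMe3)2, DME, −60 °C; then 8, −60 °C → rt
Reagents that add atoms: none
Why: Julia–Kocienski olefination, in which the metalated sulfone adds to the aldehyde and Smiles rearrangement with loss of SO2 gives the E disubstituted alkene, while the E trisubstituted alkene comes ready-made in 8 and the carbanion sits beside, not on, the stereocentre.

**Step 7**
Reactants: 9 ethyl (2E,4E)-3-methyl-5-[(1S)-2,6,6-trimethylcyclohex-2-en-1-yl]penta-2,4-dienoate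
Product: 10 ethyl (2E,4E)-3-methyl-5-[(1S)-2,6,6-trimethyl-4-oxocyclohex-2-en-1-yl]penta-2,4-dienoate
Conditions: Rh2(cap)4 (dirhodium tetracaprolactamate, 1 mol %), t-BuOOH (70% aq., 5 equiv), ClCH2CH2Cl, 40 °C
Reagents that add atoms: tert-butyl hydroperoxide, CC(C)(C)OO
Why: Allylic C–H oxidation by a tert-butylperoxyl radical chain at the unhindered ring CH2 next to the electron-rich trisubstituted alkene (the position at which α-ionone itself is oxidised), under base-free conditions that leave the now acidic ring methine alone.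

**Step 8**
Reactants: 10 ethyl (2E,4E)-3-methyl-5-[(1S)-2,6,6-trimethyl-4-oxocyclohex-2-en-1-yl]penta-2,4-dienoate
Product: 11 ethyl (2E,4E)-5-[(1S)-4-hydroxy-2,6,6-trimethylcyclohex-2-en-1-yl]-3-methylpenta-2,4-dienoate (both C4 epimers)
Conditions: NaBH4, CeCl3·7H2O, MeOH, −20 °C
Reagents that add atoms: none
Why: Luche 1,2-reduction of the enone, which spares the dienoate and gives a temporary carbinol centre whose epimer ratio is irrelevant.

**Step 9**
Reactants: 11 ethyl (2E,4E)-5-[(1S)-4-hydroxy-2,6,6-trimethylcyclohex-2-en-1-yl]-3-methylpenta-2,4-dienoate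
Product: 12 ethyl (2E,4E)-5-[(1S)-4-{[tert-butyl(dimethyl)silyl]oxy}-2,6,6-trimethylcyclohex-2-en-1-yl]-3-methylpenta-2,4-dienoate (both C4 epimers)
Conditions: TBSCl, imidazole, DMF, rt
Reagents that add atoms: tert-butyl(chloro)dimethylsilane, CC(C)(C)[Si](C)(C)Cl
Why: Standard silylation of a secondary alcohol, masking the ring oxygen against the hydride and carbanion steps that follow.

**Step 10**
Reactants: 12 ethyl (2E,4E)-5-[(1S)-4-{[tert-butyl(dimethyl)silyl]oxy}-2,6,6-trimethylcyclohex-2-en-1-yl]-3-methylpenta-2,4-dienoate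
Product: 13 (2E,4E)-5-[(1S)-4-{[tert-butyl(dimethyl)silyl]oxy}-2,6,6-trimethylcyclohex-2-en-1-yl]-3-methylpenta-2,4-dien-1-ol (both C4 epimers)
Conditions: i-Bu2AlH (2.5 equiv), CH2Cl2, −78 °C; then aq. potassium sodium tartrate (KNaC4H4O6)
Reagents that add atoms: none
Why: Hydride reduction of the conjugated ester to the allylic alcohol at low temperature, with the silyl ether and alkenes inert.

**Step 11**
Reactants: 13 (2E,4E)-5-[(1S)-4-{[tert-butyl(dimethyl)silyl]oxy}-2,6,6-trimethylcyclohex-2-en-1-yl]-3-methylpenta-2,4-dien-1-ol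
Product: 14 (2E,4E)-5-[(1S)-4-{[tert-butyl(dimethyl)silyl]oxy}-2,6,6-trimethylcyclohex-2-en-1-yl]-3-methylpenta-2,4-dienal (both C4 epimers)
Conditions: MnO2 (activated, excess), CH2Cl2, rt, dark
Reagents that add atoms: none
Why: Selective MnO2 oxidation of the allylic primary alcohol to the dienal under neutral conditions, without over-oxidation.

**Step 12**
Reactants: 14 (2E,4E)-5-[(1S)-4-{[tert-butyl(dimethyl)silyl]oxy}-2,6,6-trimethylcyclohex-2-en-1-yl]-3-methylpenta-2,4-dienal; 15 ethyl (2E)-4-(diethoxyphosphoryl)-3-methylbut-2-enoate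
Product: 16 ethyl (2E,4E,6E,8E)-9-[(1S)-4-{[tert-butyl(dimethyl)silyl]oxy}-2,6,6-trimethylcyclohex-2-en-1-yl]-3,7-dimethylnona-2,4,6,8-tetraenoate (both C4 epimers)
Conditions: 15, n-BuLi, THF/DMPU, −78 °C; then 14, −78 → 0 °C
Reagents that add atoms: none
Why: Vinylogous Horner–Wadsworth–Emmons olefination, which forms the new disubstituted alkene E, the minor 2Z isomer from the reagent's trisubstituted alkene being removed by chromatography.

**Step 13**
Reactants: 16 ethyl (2E,4E,6E,8E)-9-[(1S)-4-{[tert-butyl(dimethyl)silyl]oxy}-2,6,6-trimethylcyclohex-2-en-1-yl]-3,7-dimethylnona-2,4,6,8-tetraenoate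
Product: 17 (2E,4E,6E,8E)-9-[(1S)-4-{[tert-butyl(dimethyl)silyl]oxy}-2,6,6-trimethylcyclohex-2-en-1-yl]-3,7-dimethylnona-2,4,6,8-tetraen-1-ol (both C4 epimers)
Conditions: i-Bu2AlH (2.5 equiv), CH2Cl2, −78 °C; then aq. potassium sodium tartrate (KNaC4H4O6)
Reagents that add atoms: none
Why: The same low-temperature ester-to-allylic-alcohol hydride reduction as in step 10.

**Step 14**
Reactants: 17 (2E,4E,6E,8E)-9-[(1S)-4-{[tert-butyl(dimethyl)silyl]oxy}-2,6,6-trimethylcyclohex-2-en-1-yl]-3,7-dimethylnona-2,4,6,8-tetraen-1-ol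
Product: 18 (2E,4E,6E,8E)-9-[(1S)-4-{[tert-butyl(dimethyl)silyl]oxy}-2,6,6-trimethylcyclohex-2-en-1-yl]-3,7-dimethylnona-2,4,6,8-tetraenal (both C4 epimers)
Conditions: MnO2 (activated, excess), CH2Cl2, rt, dark
Reagents that add atoms: none
Why: MnO2 oxidation of the polyenylic primary alcohol, the standard retinol-to-retinal type conversion.

**Step 15**
Reactants: 19 methyl (2E)-2-methylbut-2-enoate (methyl tiglate)
Product: 20 methyl (2E)-4-bromo-2-methylbut-2-enoate
Conditions: NBS, AIBN (cat.), PhCF3, 85 °C; distillation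
Reagents that add atoms: N-bromosuccinimide, O=C1CCC(=O)N1Br
Why: Wohl–Ziegler allylic bromination, which favours the γ-methyl group of the tiglate.

**Step 16**
Reactants: 20 methyl (2E)-4-bromo-2-methylbut-2-enoate
Product: 21 methyl (2E)-4-(diethoxyphosphoryl)-2-methylbut-2-enoate
Conditions: P(OEt)3, neat, 130 °C, EtBr distilled off
Reagents that add atoms: triethyl phosphite, CCOP(OCC)OCC
Why: Michaelis–Arbuzov reaction of a primary allylic bromide.

**Step 17**
Reactants: 18 (2E,4E,6E,8E)-9-[(1S)-4-{[tert-butyl(dimethyl)silyl]oxy}-2,6,6-trimethylcyclohex-2-en-1-yl]-3,7-dimethylnona-2,4,6,8-tetraenal; 21 methyl (2E)-4-(diethoxyphosphoryl)-2-methylbut-2-enoate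
Product: 22 methyl (2E,4E,6E,8E,10E,12E)-13-[(1S)-4-{[tert-butyl(dimethyl)silyl]oxy}-2,6,6-trimethylcyclohex-2-en-1-yl]-2,7,11-trimethyltrideca-2,4,6,8,10,12-hexaenoate (both C4 epimers)
Conditions: 21, NaH, THF, 0 °C; then 18, 0 °C → rt, dark
Reagents that add atoms: none
Why: Horner–Wadsworth–Emmons olefination with the C5 phosphonate, which gives the E alkene and installs the methyl ester directly.

**Step 18**
Reactants: 22 methyl (2E,4E,6E,8E,10E,12E)-13-[(1S)-4-{[tert-butyl(dimethyl)silyl]oxy}-2,6,6-trimethylcyclohex-2-en-1-yl]-2,7,11-trimethyltrideca-2,4,6,8,10,12-hexaenoate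
Product: 23 methyl (2E,4E,6E,8E,10E,12E)-13-[(1S)-4-hydroxy-2,6,6-trimethylcyclohex-2-en-1-yl]-2,7,11-trimethyltrideca-2,4,6,8,10,12-hexaenoate (both C4 epimers)
Conditions: Bu4NF, AcOH, THF, 0 °C → rt, dark
Reagents that add atoms: none
Why: Fluoride desilylation, buffered with acetic acid so that neither the methyl ester nor the ring methine meets free alkoxide.

**Step 19**
Reactants: 23 methyl (2E,4E,6E,8E,10E,12E)-13-[(1S)-4-hydroxy-2,6,6-trimethylcyclohex-2-en-1-yl]-2,7,11-trimethyltrideca-2,4,6,8,10,12-hexaenoate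
Product: 24 methyl (2E,4E,6E,8E,10E,12E)-2,7,11-trimethyl-13-[(1S)-2,6,6-trimethyl-4-oxocyclohex-2-en-1-yl]trideca-2,4,6,8,10,12-hexaenoate
Conditions: MnO2 (activated, excess), CH2Cl2, rt, dark, argon
Reagents that add atoms: none
Why: MnO2 oxidation of the secondary allylic alcohol to the enone converges both carbinol epimers on one product under neutral conditions, so the S methine (set in step 3, now flanked by enone and polyene) is not epimerised.

**Compound list**
1 | 2,4,4-trimethylcyclohex-2-en-1-one | O=C1C(C)=CC(C)(C)CC1 | starting material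
2 | (1R)-2,4,4-trimethylcyclohex-2-en-1-ol | O[C@H]1C(C)=CC(C)(C)CC1 | intermediate
3 | tributyl({[(1R)-2,4,4-trimethylcyclohex-2-en-1-yl]oxy}methyl)stannane | CCCC[Sn](CCCC)(CCCC)CO[C@H]1C(C)=CC(C)(C)CC1 | intermediate
4 | ({[(1R)-2,4,4-trimethylcyclohex-2-en-1-yl]oxy}methyl)lithium (lithiomethyl ether) | [Li]CO[C@H]1C(C)=CC(C)(C)CC1 | intermediate (not isolated)
5 | [(1S)-2,6,6-trimethylcyclohex-2-en-1-yl]methanol, (S)-α-cyclogeraniol | OC[C@@H]1C(C)=CCCC1(C)C | intermediate
6 | 1-phenyl-5-({[(1S)-2,6,6-trimethylcyclohex-2-en-1-yl]methyl}sulfanyl)-1H-tetrazole | c1ccccc1-n1nnnc1SC[C@@H]1C(C)=CCCC1(C)C | intermediate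
7 | 1-phenyl-5-({[(1S)-2,6,6-trimethylcyclohex-2-en-1-yl]methyl}sulfonyl)-1H-tetrazole | c1ccccc1-n1nnnc1S(=O)(=O)C[C@@H]1C(C)=CCCC1(C)C | intermediate
8 | ethyl (2E)-3-methyl-4-oxobut-2-enoate | CCOC(=O)/C=C(C)/C=O | starting material
9 | ethyl (2E,4E)-3-methyl-5-[(1S)-2,6,6-trimethylcyclohex-2-en-1-yl]penta-2,4-dienoate | CCOC(=O)/C=C(C)/C=C/[C@@H]1C(C)=CCCC1(C)C | intermediate
10 | ethyl (2E,4E)-3-methyl-5-[(1S)-2,6,6-trimethyl-4-oxocyclohex-2-en-1-yl]penta-2,4-dienoate | CCOC(=O)/C=C(C)/C=C/[C@@H]1C(C)=CC(=O)CC1(C)C | intermediate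
11 | ethyl (2E,4E)-5-[(1S)-4-hydroxy-2,6,6-trimethylcyclohex-2-en-1-yl]-3-methylpenta-2,4-dienoate, both C4 epimers | CCOC(=O)/C=C(C)/C=C/[C@@H]1C(C)=CC(O)CC1(C)C | intermediate
12 | ethyl (2E,4E)-5-[(1S)-4-{[tert-butyl(dimethyl)silyl]oxy}-2,6,6-trimethylcyclohex-2-en-1-yl]-3-methylpenta-2,4-dienoate, both C4 epimers | CCOC(=O)/C=C(C)/C=C/[C@@H]1C(C)=CC(O[Si](C)(C)C(C)(C)C)CC1(C)C | intermediate
13 | (2E,4E)-5-[(1S)-4-{[tert-butyl(dimethyl)silyl]oxy}-2,6,6-trimethylcyclohex-2-en-1-yl]-3-methylpenta-2,4-dien-1-ol, both C4 epimers | OC/C=C(C)/C=C/[C@@H]1C(C)=CC(O[Si](C)(C)C(C)(C)C)CC1(C)C | intermediate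
14 | (2E,4E)-5-[(1S)-4-{[tert-butyl(dimethyl)silyl]oxy}-2,6,6-trimethylcyclohex-2-en-1-yl]-3-methylpenta-2,4-dienal, both C4 epimers | O=C/C=C(C)/C=C/[C@@H]1C(C)=CC(O[Si](C)(C)C(C)(C)C)CC1(C)C | intermediate
15 | ethyl (2E)-4-(diethoxyphosphoryl)-3-methylbut-2-enoate | CCOC(=O)/C=C(C)/CP(=O)(OCC)OCC | starting material
16 | ethyl (2E,4E,6E,8E)-9-[(1S)-4-{[tert-butyl(dimethyl)silyl]oxy}-2,6,6-trimethylcyclohex-2-en-1-yl]-3,7-dimethylnona-2,4,6,8-tetraenoate, both C4 epimers | CCOC(=O)/C=C(C)/C=C/C=C(C)/C=C/[C@@H]1C(C)=CC(O[Si](C)(C)C(C)(C)C)CC1(C)C | intermediate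
17 | (2E,4E,6E,8E)-9-[(1S)-4-{[tert-butyl(dimethyl)silyl]oxy}-2,6,6-trimethylcyclohex-2-en-1-yl]-3,7-dimethylnona-2,4,6,8-tetraen-1-ol, both C4 epimers | OC/C=C(C)/C=C/C=C(C)/C=C/[C@@H]1C(C)=CC(O[Si](C)(C)C(C)(C)C)CC1(C)C | intermediate
18 | (2E,4E,6E,8E)-9-[(1S)-4-{[tert-butyl(dimethyl)silyl]oxy}-2,6,6-trimethylcyclohex-2-en-1-yl]-3,7-dimethylnona-2,4,6,8-tetraenal, both C4 epimers | O=C/C=C(C)/C=C/C=C(C)/C=C/[C@@H]1C(C)=CC(O[Si](C)(C)C(C)(C)C)CC1(C)C | intermediate
19 | methyl (2E)-2-methylbut-2-enoate (methyl tiglate) | COC(=O)/C(C)=C/C | starting material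
20 | methyl (2E)-4-bromo-2-methylbut-2-enoate | COC(=O)/C(C)=C/CBr | intermediate
21 | methyl (2E)-4-(diethoxyphosphoryl)-2-methylbut-2-enoate | COC(=O)/C(C)=C/CP(=O)(OCC)OCC | intermediate
22 | methyl (2E,4E,6E,8E,10E,12E)-13-[(1S)-4-{[tert-butyl(dimethyl)silyl]oxy}-2,6,6-trimethylcyclohex-2-en-1-yl]-2,7,11-trimethyltrideca-2,4,6,8,10,12-hexaenoate, both C4 epimers | COC(=O)/C(C)=C/C=C/C=C(C)/C=C/C=C(C)/C=C/[C@@H]1C(C)=CC(O[Si](C)(C)C(C)(C)C)CC1(C)C | intermediate
23 | methyl (2E,4E,6E,8E,10E,12E)-13-[(1S)-4-hydroxy-2,6,6-trimethylcyclohex-2-en-1-yl]-2,7,11-trimethyltrideca-2,4,6,8,10,12-hexaenoate, both C4 epimers | COC(=O)/C(C)=C/C=C/C=C(C)/C=C/C=C(C)/C=C/[C@@H]1C(C)=CC(O)CC1(C)C | intermediate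
24 | methyl (2E,4E,6E,8E,10E,12E)-2,7,11-trimethyl-13-[(1S)-2,6,6-trimethyl-4-oxocyclohex-2-en-1-yl]trideca-2,4,6,8,10,12-hexaenoate | COC(=O)/C(C)=C/C=C/C=C(C)/C=C/C=C(C)/C=C/[C@@H]1C(C)=CC(=O)CC1(C)C | target

**Totals**
Total step count: 19. Longest linear sequence: 17 (steps 1–14 and 17–19); steps 15–16 make phosphonate 21 on the side.

**Three steps most likely to fail**

Step 3 (Still–Wittig rearrangement). The new C–C bond forms next to the quaternary carbon, so a [1,2]-shift or simple protonation of 4 can compete. The fallback sets out from 2 and comes back at 5. Alcohol 2 is heated with N,N-dimethylformamide dimethyl acetal in xylene at 140 °C; the alkoxy(amino)carbene formed by loss of methanol undergoes a Büchi [2,3] rearrangement on the same face and gives (1S)-N,N,2,6,6-pentamethylcyclohex-2-ene-1-carboxamide F1. Reduction of this tertiary amide with LiH2NBH3 in THF (0 °C → rt) then gives alcohol 5.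

Step 6 (Julia–Kocienski olefination). The E/Z ratio at the new alkene may be modest, and the sulfonyl carbanion may add in conjugate fashion to the doubly activated alkene of 8. The fallback reverses the polarity; it sets out from 5 and comes back at 9. Alcohol 5 is oxidised with Dess–Martin periodinane and NaHCO3 in CH2Cl2 at 0 °C to (1S)-2,6,6-trimethylcyclohex-2-ene-1-carbaldehyde F2, which is configurationally labile and is used at once. It is added at −78 °C to the lithium anion of phosphonate 15 (n-BuLi, THF/DMPU), and the Horner–Wadsworth–Emmons reaction gives 9 after chromatographic removal of the 2Z isomer.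

Step 7 (allylic oxidation). Attack at the doubly allylic ring methine or over-oxidation of enone 10 may lower the yield. The fallback moves the oxidation one stage earlier, onto a substrate whose methine is not doubly allylic; it sets out from 7 and comes back at 12. Sulfone 7 is oxidised with Rh2(cap)4 and t-BuOOH as above to 1-phenyl-5-({[(1S)-2,6,6-trimethyl-4-oxocyclohex-2-en-1-yl]methyl}sulfonyl)-1H-tetrazole F3, which is kept away from base because sulfinate can be lost by vinylogous elimination. Reduction with i-Bu2AlH in CH2Cl2 at −78 °C gives 5-({[(1S)-4-hydroxy-2,6,6-trimethylcyclohex-2-en-1-yl]methyl}sulfonyl)-1-phenyl-1H-tetrazole F4 as a mixture of C4 epimers. Silylation with TBSCl and imidazole gives 5-({[(1S)-4-{[tert-butyl(dimethyl)silyl]oxy}-2,6,6-trimethylcyclohex-2-en-1-yl]methyl}sulfonyl)-1-phenyl-1H-tetrazole F5. Julia–Kocienski olefination of F5 with 8 (KN(SiMe3)2, DME, −60 °C → rt) gives 12 directly, so steps 7–9 are no longer needed.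

**Further compounds**
F1 | step 3 | (1S)-N,N,2,6,6-pentamethylcyclohex-2-ene-1-carboxamide | CN(C)C(=O)[C@@H]1C(C)=CCCC1(C)C
F2 | step 6 | (1S)-2,6,6-trimethylcyclohex-2-ene-1-carbaldehyde | O=C[C@@H]1C(C)=CCCC1(C)C
F3 | step 7 | 1-phenyl-5-({[(1S)-2,6,6-trimethyl-4-oxocyclohex-2-en-1-yl]methyl}sulfonyl)-1H-tetrazole | c1ccccc1-n1nnnc1S(=O)(=O)C[C@@H]1C(C)=CC(=O)CC1(C)C
F4 | step 7 | 5-({[(1S)-4-hydroxy-2,6,6-trimethylcyclohex-2-en-1-yl]methyl}sulfonyl)-1-phenyl-1H-tetrazole, both C4 epimers | c1ccccc1-n1nnnc1S(=O)(=O)C[C@@H]1C(C)=CC(O)CC1(C)C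
F5 | step 7 | 5-({[(1S)-4-{[tert-butyl(dimethyl)silyl]oxy}-2,6,6-trimethylcyclohex-2-en-1-yl]methyl}sulfonyl)-1-phenyl-1H-tetrazole, both C4 epimers | c1ccccc1-n1nnnc1S(=O)(=O)C[C@@H]1C(C)=CC(O[Si](C)(C)C(C)(C)C)CC1(C)C
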